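Early on, the precatalyst spends partner to become free catalyst, while starting material enters the round portion by portion.

    partner + catalyst intermediate A → catalyst intermediate B (k1 = 0.17 L mol⁻¹ s⁻¹)
    starting material + free catalyst ⇌ catalyst intermediate A (K2 = 8.8 L mol⁻¹, k2 = 0.21 L mol⁻¹ s⁻¹)
    partner + precatalyst → free catalyst + spent reagent (k3 = 0.15 L mol⁻¹ s⁻¹)
    catalyst intermediate C ⇌ released group + catalyst intermediate D (K4 = 0.091 M, k4 = 0.053 s⁻¹)
    catalyst intermediate B ⇌ catalyst intermediate C (K5 = 1.1, k5 = 0.19 s⁻¹)
    catalyst intermediate D ⇌ free catalyst + target (K6 = 0.25 M, k6 = 0.25 s⁻¹)

| flask | starting material | partner | precatalyst | time | remark |
|---|---|---|---|---|---|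
| Saturday's | 0.25 M (in portions, 4) | 0.263 M | 10 mM | 20 min | the portions of starting material follow each other after 4.0 min, the first at the start |
| Monday's | 0.25 M (in portions, 4) | 0.263 M | 30 mM | 20 min | the portions of starting material follow each other after 4.0 min, the first at the start |
| Tuesday's | 0.25 M (in portions, 4) | 0.263 M | 100 mM | 20 min | the portions of starting material follow each other after 4.0 min, the first at the start |

- amount of target at the end, in percent of the starting material charged for Saturday's, Monday's, Tuesday's, in this order
- how the row runs (rises all the way / hardly changes / falls, then rises / falls all the way / rises, then falls)

- "hardly changes" means that all values lie within two and a half points (for a concentration: within two and a half percent of the largest)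
- run time (Saturday's): 20 min

The reckoning here builds the flask by hand, one process at a time, and counts target as a fraction of the charged starting material. First comes the main step by itself, with the whole catalyst sitting as intermediate A and partner at its charge. A turnover then takes 22.4 s, and Saturday's flask would make 215 % of the charge, an impossible figure.

Next comes the binding of starting material, with the pool taken at half the charge as an assumption. Counting the bound starting material that falls back off, binding adds 58.4 s per turnover, and Saturday's figure drops to 59.4 %.

The three later forward steps add 28.1 s. The turnover time becomes 109 s, and the count reads 44.1 % for Saturday's flask and 132 % for Monday's. This count leaves out the backward steps after binding.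

Last comes activation. Its half-life at the partner charge is 17.6 s, far shorter than the run, so each precatalyst takes one partner early. Catalyst intermediates B, C and D also carry partner. If the catalyst is assumed to spread evenly over its 5 forms, these 3 hold 60.0 % of it. Tuesday's flask can then make 41.2 % of the charge. That figure is the partner allowance: partner charged, less the precatalyst charge, less the partner held on the catalyst, per charged starting material.

The allowance is 98.8 % for Saturday's flask and 86.0 % for Monday's. The reckoning takes the smaller of count and allowance in each flask. The smaller is the count for Saturday's flask, at 44.1 %, and the allowance for Monday's flask, at 86.0 %. For Tuesday's flask the reckoning makes partner the limiting reagent, at 41.2 %. The reckoned row therefore rises, then falls.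

The forecast gives 23 %, 47 % and 42 %, with the shape "rises, then falls", holding that “more catalyst gives more target” at the lower charges, and it parts from this reckoning most at Monday's flask, 47 % against 86.0 %.

The simulation gives 28.7 %, 49.1 % and 43.0 %, with the shape "rises, then falls" and the turn near 50 mM. Saturday's and Monday's values stand below this reckoning. Tuesday's flask ends with 2.52 % of its partner left, against 67.0 % in Saturday's. Its intermediates B, C and D hold 48.9 % of the catalyst, which moves its allowance to 45.7 %. Monday's flask ends short of its allowance of 86.0 %, with 35.2 % of its partner left; after 200 min, its target stands at 81.8 %, with 1.84 % of the partner left.

The constants are invented; no experiment stands behind them.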